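Temperature reaches these flasks first through the precatalyst, which releases free catalyst, so ask how much of the catalyst charge is working during the run.

    reagent + catalyst intermediate B → free catalyst + right-handed product (k1 = 5.3 L mol⁻¹ s⁻¹, Ea1 = 46.0 kJ mol⁻¹)
    reagent + catalyst intermediate A → free catalyst + left-handed product (k2 = 450 L mol⁻¹ s⁻¹, Ea2 = 42.0 kJ mol⁻¹)
    free catalyst + left-handed substrate ⇌ catalyst intermediate A (K3 = 1.4 L mol⁻¹, k3 = 4300 L mol⁻¹ s⁻¹, Ea3 = 42.0 kJ mol⁻¹, ΔH3 = −14.0 kJ mol⁻¹)
    precatalyst → free catalyst (k4 = 0.013 s⁻¹, Ea4 = 99.0 kJ mol⁻¹)
    free catalyst + right-handed substrate ⇌ catalyst intermediate B (K5 = 6.0 L mol⁻¹, k5 = 3800 L mol⁻¹ s⁻¹, Ea5 = 37.0 kJ mol⁻¹, ΔH5 = −23.0 kJ mol⁻¹)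
    (constants at 100 °C)

in all of them: left-handed substrate 0.35 M; reagent 0.210 M; precatalyst 0.42 mM; right-handed substrate 0.35 M; time 30 s

| charge | remark | temperature |
|---|---|---|
| amber | at 120 °C until 15 s, from then on at 100 °C |  |
| teal |  | 100 °C |
| blue |  | 120 °C |

- free catalyst is single-handed; left-handed substrate and right-handed substrate are mirror images of each other, charged as a racemate, each of them at the stated concentration
- constants are those at 100 °C; use the activation energies and enthalpies for any other temperature

- the flask with the highest amount of left-handed product, in percent of the left-handed substrate and right-handed substrate together charged ("all alike" if they lie within 1.5 percentage points) (amber / teal / blue / all alike)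
- final left-handed product, as a percentage of the left-handed substrate and right-handed substrate together charged, in amber
- final left-handed product, as a percentage of the left-handed substrate and right-handed substrate together charged, in teal
- final left-handed product, as a percentage of the left-handed substrate and right-handed substrate together charged, in blue

Start with the release. 0.0659 s⁻¹ is the release constant at 120 °C, so the precatalyst lifetime there is 15.2 s, against 76.9 s at 100 °C. The run of 30 s is longer than the hot lifetime and shorter than the cold one.

Now freeze what barely moves. At 100 °C, catalyst intermediate A falls back at 3070 s⁻¹, far faster than the reagent carries it forward, at 94.5 s⁻¹, so I treat binding as an equilibrium. With both substrates held at their charges, intermediate A is 13.6% of the released catalyst at 100 °C. With the hot constants 1.11 L mol⁻¹ and 4.11 L mol⁻¹, it is 13.8% at 120 °C. Multiplying by the forward constant of step 2 gives a coefficient of 61.4 L mol⁻¹ s⁻¹ cold and 123 L mol⁻¹ s⁻¹ hot. The step to right-handed product makes no difference to this count, so I drop it. The reagent then decays pseudo-first-order: the fraction left is the exponential of minus coefficient, times catalyst charge, times time.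

But the time needs correcting, since precatalyst not yet released is catalyst missing. Summed over a run, that loss comes to the lifetime multiplied by the fraction released. Teal's 30 s is therefore worth 5.16 s, the working time: the seconds the whole catalyst charge, free from the start, would need for the same catalyst output. Blue has 16.9 s. Amber has 5.47 s hot and 9.93 s cold.

My left-handed product is then 3.74% in teal, 12.5% in amber and 17.5% in blue. Blue's figure should read high, since that much product would take 35.0% of the left-handed substrate I froze.

The forecast names blue, with 11.4% for amber, 3.6% for teal and 15.4% for blue, starting from the view that “Catalyst release is slow, while substrate binding is fast”. For blue it stands below my figure; its coefficient at 120 °C, which counts both product channels, falls from 129 to 95, while I kept mine for the left-handed channel frozen.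

The simulation gives blue as the highest, at 15.3%, with amber at 11.2% and teal at 3.54%. At the end of blue, 69% of the charged left-handed substrate is still there, unbound. Put the working time to use by running my reckoning backwards on blue's left-handed product: over 16.9 s it reads as a coefficient of 100 L mol⁻¹ s⁻¹, below the frozen 123 L mol⁻¹ s⁻¹.

A neighbouring flask is like blue but holds 0.84 M of reagent, so its working time is still 16.9 s. Reagent is now the plentiful partner, at 2.40 equiv to the left-handed substrate, so I freeze it at its charge and let the left-handed substrate decay instead, which gives 43.9%. The simulation gives 40.4%, with 63% of the reagent left.

The numbers stand for no real mixture, and the outcome is calculated.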